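**Strategy.** Everything rests on opening the cyclohexenone ring (C1 = ketone carbon, C2/C3 = alkene, C4/C5 = carbinols, C6 = CH carrying the acid arm) at the C4–C5 bond of its cis-1,2-diol, read as a pinacol retron. Both carbons become aldehyde carbons of like polarity in an acyclic (Z)-hex-2-enedial, assembled by an Evans syn-aldol with an ynal and a hydroxyl-directed trans-hydroalumination/iodination. A SmI2 pinacol cyclisation reunites them: in one operation it closes the six-membered ring and sets both hydroxyl stereocentres, cis to each other and trans to the C6 allyl group. Oxidation at C1, cross-metathesis, α-iodination/Suzuki coupling and acidolysis complete the target.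

Key step: step 9

Remark: the target is read as a 4,5-cis-diol with the C6 substituent trans to the C5 hydroxyl, (1S,5R,6S) in the numbering of the final name and (R) in the side chain; compounds 1, 2, 4, 20, 23, 24 (THF solution) and 26 are taken as commercial.

**Route**

Step 1
Reactants: 1 (4R)-4-benzyl-1,3-oxazolidin-2-one; 2 pent-4-enoyl chloride
Product: 3 (4R)-4-benzyl-3-(pent-4-enoyl)-1,3-oxazolidin-2-one
Conditions: Et3N, DMAP (cat.), CH2Cl2, 0 °C → rt
Reagents that add atoms: none
Why: N-acylation of the oxazolidinone with the acid chloride under Et3N/DMAP catalysis is the standard way to load the Evans auxiliary and creates no stereocentre.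

Step 2
Reactants: 4 1-methoxy-4-[(prop-2-yn-1-yloxy)methyl]benzene (PMB propargyl ether)
Product: 6 4-[(4-methoxybenzyl)oxy]but-2-ynal, via lithium acetylide 5 (not isolated)
Conditions: n-BuLi, THF, −78 °C; DMF, −78 → 0 °C; reverse quench into aq. KH2PO4
Reagents that add atoms: N,N-dimethylformamide, CN(C)C=O
Why: Deprotonation of the terminal alkyne and formylation of the lithium acetylide with DMF is the standard ynal synthesis, the buffered reverse quench keeping dimethylamine from adding to the ynal.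

Step 3
Reactants: 3 (4R)-4-benzyl-3-(pent-4-enoyl)-1,3-oxazolidin-2-one; 6 4-[(4-methoxybenzyl)oxy]but-2-ynal
Product: 8 (4R)-4-benzyl-3-[(2R,3R)-3-hydroxy-6-[(4-methoxybenzyl)oxy]-2-(prop-2-en-1-yl)hex-4-ynoyl]-1,3-oxazolidin-2-one, via boron enolate 7 (not isolated)
Conditions: Bu2BOTf, i-Pr2NEt, CH2Cl2, −78 → 0 °C; 6, −78 → −10 °C; pH 7 buffer, MeOH, H2O2, 0 °C
Reagents that add atoms: none
Why: Evans syn-aldol reaction in which the (Z)-boron enolate reacts through a Zimmerman–Traxler chair on the face opposite the benzyl group of the (R)-auxiliary, which sets the allyl-bearing carbon (later ring C6) as (2R) and the carbinol as (3R), a syn pair.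

Step 4
Reactants: 8 aldol adduct
Product: 9 (2S,3R)-6-[(4-methoxybenzyl)oxy]-2-(prop-2-en-1-yl)hex-4-yne-1,3-diol
Conditions: LiBH4, MeOH (1 equiv), THF, 0 °C
Reagents that add atoms: none
Why: Reductive removal of the Evans auxiliary with LiBH4 gives the primary alcohol without touching the alkyne or the PMB ether, and both stereocentres are left as set.

Step 5
Reactants: 9 (2S,3R)-alkynediol
Product: 11 (2S,3R,4Z)-5-iodo-6-[(4-methoxybenzyl)oxy]-2-(prop-2-en-1-yl)hex-4-ene-1,3-diol, via alkenylalanate 10 (not isolated)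
Conditions: NaAlH2(OCH2CH2OMe)2 (Red-Al), THF, 0 °C → rt; I2, −78 → 0 °C; aq. potassium sodium tartrate, Na2S2O3
Reagents that add atoms: iodine, II
Why: Hydroxyl-directed trans-hydroalumination of the propargylic alkoxide places hydrogen on the proximal and aluminium on the distal alkyne carbon in a five-membered alanate, and iodinolysis with retention gives the (Z)-vinyl iodide in which the carbinol carbon and iodine are cis, the geometry the ring closure needs.

Step 6
Reactants: 11 (Z)-iodo diol
Product: 12 (2S,3R,4Z)-5-iodo-6-[(4-methoxybenzyl)oxy]-2-(prop-2-en-1-yl)-1,3-bis(triethylsilyloxy)hex-4-ene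
Conditions: TESCl, imidazole, DMAP (cat.), CH2Cl2, 0 °C → rt
Reagents that add atoms: chlorotriethylsilane, CC[Si](Cl)(CC)CC
Why: Silylation of both hydroxyl groups masks the secondary carbinol, which would otherwise form a lactol with the later cis-aldehyde, and leaves the primary position in a form that Swern conditions can oxidise directly.

Step 7
Reactants: 12 bis-TES (Z)-vinyl iodide
Product: 14 (2Z,4S,5S)-2-{[(4-methoxybenzyl)oxy]methyl}-5-(prop-2-en-1-yl)-4,6-bis(triethylsilyloxy)hex-2-enal, via alkenyllithium 13 (not isolated)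
Conditions: t-BuLi (2.1 equiv), Et2O, −78 °C; DMF, −78 → −40 °C; aq. NH4Cl
Reagents that add atoms: N,N-dimethylformamide, CN(C)C=O
Why: Iodine–lithium exchange with two equivalents of t-BuLi occurs with retention of alkene geometry and the alkenyllithium is formylated by DMF (Bouveault-type formylation), which should give the (Z)-enal with the formyl group cis to the silyloxy-bearing carbon.

Step 8
Reactants: 14 (Z)-enal
Product: 15 (2Z,4S,5R)-2-{[(4-methoxybenzyl)oxy]methyl}-5-(prop-2-en-1-yl)-4-(triethylsilyloxy)hex-2-enedial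
Conditions: (COCl)2, DMSO, CH2Cl2, −78 → −40 °C; Et3N, −78 → 0 °C; used crude
Reagents that add atoms: none
Why: Under Swern conditions the activated DMSO cleaves the unhindered primary TES ether and oxidises it to the aldehyde in the same flask whereas the secondary TES ether survives, so the dialdehyde should be reached without a separate deprotection.

Step 9
Reactants: 15 (Z)-hex-2-enedial
Product: 16 (1S,2R,5S,6S)-3-{[(4-methoxybenzyl)oxy]methyl}-6-(prop-2-en-1-yl)-5-(triethylsilyloxy)cyclohex-3-ene-1,2-diol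
Conditions: SmI2 (3 equiv, 0.1 M in THF), slow addition of 15 (final 0.01 M), THF, −78 °C, no proton source, no HMPA; aq. NaHCO3
Reagents that add atoms: none
Why: SmI2 transfers one electron to each carbonyl group (the enal first) and the two ketyl carbons, held on trivalent samarium, couple to the 1,2-diolate; the closest known reaction type is the SmI2-mediated intramolecular pinacol coupling of 1,6-dialdehydes to cis-cyclohexane-1,2-diols. The six-membered carbocycle closes in a 6-exo mode with respect to the attacked aldehyde carbonyl, both oxygen atoms ending outside the ring. The cis relation of the two new hydroxyl groups should come from the samarium ion that bridges both oxygen atoms in the cyclic transition state, and their trans relation to the allyl group from the existing allyl-bearing stereocentre, which keeps its substituent equatorial in the chair-like transition state, reinforced by the trans OTES group. The step needs carbonyl–carbonyl coupling rather than 4-exo attack on the enal β-carbon, conjugate reduction or loss of the γ-silyloxy group: the (Z) geometry holds the enal carbonyl carbon within reach of the aldehyde, the more easily reduced enal carries the first ketyl, and aprotic conditions at low temperature disfavour a second electron transfer before cyclisation.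

Step 10
Reactants: 16 cyclohexenediol
Product: 18 (3aS,4R,5S,7aR)-7-{[(4-methoxybenzyl)oxy]methyl}-2,2-dimethyl-4-(prop-2-en-1-yl)-3a,4,5,7a-tetrahydro-1,3-benzodioxol-5-ol, via silyl acetonide 17 (not isolated)
Conditions: Me2C(OMe)2, CSA (cat.), acetone, 0 °C → rt; then MeOH, 0 °C; Et3N quench
Reagents that add atoms: 2,2-dimethoxypropane, COC(C)(C)OC
Why: The cis-1,2-diol is locked as its acetonide (five-membered dioxolane) and the acid-labile secondary allylic TES ether is then methanolysed in the same flask, while the PMB ether survives.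

Step 11
Reactants: 18 allylic alcohol
Product: 19 (3aS,4S,7aR)-7-{[(4-methoxybenzyl)oxy]methyl}-2,2-dimethyl-4-(prop-2-en-1-yl)-3a,7a-dihydro-1,3-benzodioxol-5(4H)-one
Conditions: Dess–Martin periodinane, NaHCO3, CH2Cl2, 0 °C → rt
Reagents that add atoms: none
Why: Dess–Martin oxidation of the allylic alcohol under buffered, non-basic conditions should give the enone without epimerising the α-stereocentre (whose allyl group already sits on the favoured exo side, trans to the dioxolane) or eliminating the β-alkoxy group.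

Step 12
Reactants: 19 enone; 20 tert-butyl methacrylate (excess)
Product: 21 tert-butyl (2E)-4-[(3aS,4S,7aR)-7-{[(4-methoxybenzyl)oxy]methyl}-2,2-dimethyl-5-oxo-3a,4,5,7a-tetrahydro-1,3-benzodioxol-4-yl]-2-methylbut-2-enoate
Conditions: second-generation Hoveyda–Grubbs catalyst (5 mol %), CH2Cl2, 40 °C
Reagents that add atoms: none
Why: Olefin cross-metathesis of the terminal allyl group with excess methacrylate should give the trisubstituted enoate as the thermodynamically favoured (E)-isomer, the conjugated enone alkene being too hindered and electron-poor to take part.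

Step 13
Reactants: 21 enone ester
Product: 22 tert-butyl (2E)-4-[(3aS,4S,7aR)-6-iodo-7-{[(4-methoxybenzyl)oxy]methyl}-2,2-dimethyl-5-oxo-3a,4,5,7a-tetrahydro-1,3-benzodioxol-4-yl]-2-methylbut-2-enoate
Conditions: I2, pyridine, DMAP (cat.), CH2Cl2, rt, dark
Reagents that add atoms: iodine, II
Why: Amine-mediated α-iodination of the enone (Johnson iodination: conjugate addition of the amine, iodination of the enolate, elimination) puts iodine on ring carbon C2 under conditions too mild to epimerise C6 or eliminate the β-alkoxy group.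

Step 14
Reactants: 23 (R)-2-methyloxirane; 24 but-3-en-1-ylmagnesium bromide
Product: 25 (2R)-hept-6-en-2-ol
Conditions: CuI (10 mol %), THF, −40 → 0 °C; aq. NH4Cl
Reagents that add atoms: none
Why: CuI-catalysed opening of the epoxide by the Grignard reagent at the unsubstituted carbon leaves the (R)-stereocentre untouched.

Step 15
Reactants: 25 (2R)-hept-6-en-2-ol; 26 4,4,5,5-tetramethyl-2-vinyl-1,3,2-dioxaborolane
Product: 27 (2R,6E)-7-(4,4,5,5-tetramethyl-1,3,2-dioxaborolan-2-yl)hept-6-en-2-ol
Conditions: second-generation Grubbs catalyst (3 mol %), CH2Cl2, 40 °C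
Reagents that add atoms: none
Why: Cross-metathesis of the terminal alkene with the vinylboronate should give the (E)-alkenylboronate as the thermodynamically preferred isomer and tolerates the free hydroxyl group.

Step 16
Reactants: 22 α-iodoenone; 27 (E)-alkenylboronate
Product: 28 tert-butyl (2E)-4-[(3aS,4S,7aR)-6-[(1E,6R)-6-hydroxyhept-1-en-1-yl]-7-{[(4-methoxybenzyl)oxy]methyl}-2,2-dimethyl-5-oxo-3a,4,5,7a-tetrahydro-1,3-benzodioxol-4-yl]-2-methylbut-2-enoate
Conditions: PdCl2(dppf) (10 mol %), AsPh3, Cs2CO3, DMF/THF/H2O, rt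
Reagents that add atoms: none
Why: Suzuki–Miyaura coupling of the α-iodoenone with the (E)-alkenylboronate proceeds with retention at both sp2 carbons and should install the dienyl side chain at room temperature, mild enough for the β-alkoxy ketone.

Step 17
Reactants: 28 protected dienone
Product: 29 Pestallic acid O, (2E)-4-[(1S,5R,6S)-5,6-dihydroxy-3-[(1E,6R)-6-hydroxyhept-1-en-1-yl]-4-(hydroxymethyl)-2-oxocyclohex-3-en-1-yl]-2-methylbut-2-enoic acid
Conditions: TFA/CH2Cl2/H2O, anisole, 0 °C → rt; then brief aq. NaHCO3/MeOH to cleave any trifluoroacetate, acidify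
Reagents that add atoms: none
Why: Aqueous trifluoroacetic acid should cleave the acetonide, the PMB ether (cation trapped by anisole) and the tert-butyl ester in one acidolysis that touches no stereocentre, the β-hydroxy enone being of a type that normally tolerates such conditions.

**Compound list**

1 | (4R)-4-benzyl-1,3-oxazolidin-2-one | O=C1N[C@H](Cc2ccccc2)CO1 | starting material
2 | pent-4-enoyl chloride | C=CCCC(=O)Cl | starting material
3 | (4R)-4-benzyl-3-(pent-4-enoyl)-1,3-oxazolidin-2-one | C=CCCC(=O)N1[C@H](Cc2ccccc2)COC1=O | intermediate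
4 | 1-methoxy-4-[(prop-2-yn-1-yloxy)methyl]benzene | C#CCOCc1ccc(OC)cc1 | starting material
5 | lithium acetylide of 4 (not isolated) | [Li]C#CCOCc1ccc(OC)cc1 | intermediate
6 | 4-[(4-methoxybenzyl)oxy]but-2-ynal | O=CC#CCOCc1ccc(OC)cc1 | intermediate
7 | (Z)-dibutylboron enolate of 3 (not isolated) | C=CC/C=C(\OB(CCCC)CCCC)N1[C@H](Cc2ccccc2)COC1=O | intermediate
8 | (4R)-4-benzyl-3-[(2R,3R)-3-hydroxy-6-[(4-methoxybenzyl)oxy]-2-(prop-2-en-1-yl)hex-4-ynoyl]-1,3-oxazolidin-2-one | C=CC[C@H]([C@@H](O)C#CCOCc1ccc(OC)cc1)C(=O)N1[C@H](Cc2ccccc2)COC1=O | intermediate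
9 | (2S,3R)-6-[(4-methoxybenzyl)oxy]-2-(prop-2-en-1-yl)hex-4-yne-1,3-diol | C=CC[C@@H](CO)[C@@H](O)C#CCOCc1ccc(OC)cc1 | intermediate
10 | sodium (Z)-alkenylalanate, cyclic 2,5-dihydro-1,2-oxaluminole form, primary hydroxyl drawn free (not isolated) | C=CC[C@@H](CO)[C@H]1O[Al-](OCCOC)(OCCOC)C(COCc2ccc(OC)cc2)=C1.[Na+] | intermediate
11 | (2S,3R,4Z)-5-iodo-6-[(4-methoxybenzyl)oxy]-2-(prop-2-en-1-yl)hex-4-ene-1,3-diol | C=CC[C@@H](CO)[C@@H](O)/C=C(\I)COCc1ccc(OC)cc1 | intermediate
12 | (2S,3R,4Z)-5-iodo-6-[(4-methoxybenzyl)oxy]-2-(prop-2-en-1-yl)-1,3-bis(triethylsilyloxy)hex-4-ene | C=CC[C@@H](CO[Si](CC)(CC)CC)[C@@H](O[Si](CC)(CC)CC)/C=C(\I)COCc1ccc(OC)cc1 | intermediate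
13 | alkenyllithium from 12, geometry retained (not isolated) | C=CC[C@@H](CO[Si](CC)(CC)CC)[C@@H](O[Si](CC)(CC)CC)/C=C(\[Li])COCc1ccc(OC)cc1 | intermediate
14 | (2Z,4S,5S)-2-{[(4-methoxybenzyl)oxy]methyl}-5-(prop-2-en-1-yl)-4,6-bis(triethylsilyloxy)hex-2-enal | C=CC[C@@H](CO[Si](CC)(CC)CC)[C@@H](O[Si](CC)(CC)CC)/C=C(\C=O)COCc1ccc(OC)cc1 | intermediate
15 | (2Z,4S,5R)-2-{[(4-methoxybenzyl)oxy]methyl}-5-(prop-2-en-1-yl)-4-(triethylsilyloxy)hex-2-enedial | C=CC[C@@H](C=O)[C@@H](O[Si](CC)(CC)CC)/C=C(\C=O)COCc1ccc(OC)cc1 | intermediate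
16 | (1S,2R,5S,6S)-3-{[(4-methoxybenzyl)oxy]methyl}-6-(prop-2-en-1-yl)-5-(triethylsilyloxy)cyclohex-3-ene-1,2-diol | C=CC[C@@H]1[C@@H](O[Si](CC)(CC)CC)C=C(COCc2ccc(OC)cc2)[C@@H](O)[C@H]1O | intermediate
17 | triethylsilyl ether of 18, (3aS,4S,5S,7aR) (not isolated) | C=CC[C@@H]1[C@@H](O[Si](CC)(CC)CC)C=C(COCc2ccc(OC)cc2)[C@H]2OC(C)(C)O[C@@H]12 | intermediate
18 | (3aS,4R,5S,7aR)-7-{[(4-methoxybenzyl)oxy]methyl}-2,2-dimethyl-4-(prop-2-en-1-yl)-3a,4,5,7a-tetrahydro-1,3-benzodioxol-5-ol | C=CC[C@@H]1[C@@H](O)C=C(COCc2ccc(OC)cc2)[C@H]2OC(C)(C)O[C@@H]12 | intermediate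
19 | (3aS,4S,7aR)-7-{[(4-methoxybenzyl)oxy]methyl}-2,2-dimethyl-4-(prop-2-en-1-yl)-3a,7a-dihydro-1,3-benzodioxol-5(4H)-one | C=CC[C@@H]1C(=O)C=C(COCc2ccc(OC)cc2)[C@H]2OC(C)(C)O[C@@H]12 | intermediate
20 | tert-butyl methacrylate | C=C(C)C(=O)OC(C)(C)C | starting material
21 | tert-butyl (2E)-4-[(3aS,4S,7aR)-7-{[(4-methoxybenzyl)oxy]methyl}-2,2-dimethyl-5-oxo-3a,4,5,7a-tetrahydro-1,3-benzodioxol-4-yl]-2-methylbut-2-enoate | C/C(=C\C[C@@H]1C(=O)C=C(COCc2ccc(OC)cc2)[C@H]2OC(C)(C)O[C@@H]12)C(=O)OC(C)(C)C | intermediate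
22 | tert-butyl (2E)-4-[(3aS,4S,7aR)-6-iodo-7-{[(4-methoxybenzyl)oxy]methyl}-2,2-dimethyl-5-oxo-3a,4,5,7a-tetrahydro-1,3-benzodioxol-4-yl]-2-methylbut-2-enoate | C/C(=C\C[C@@H]1C(=O)C(I)=C(COCc2ccc(OC)cc2)[C@H]2OC(C)(C)O[C@@H]12)C(=O)OC(C)(C)C | intermediate
23 | (R)-2-methyloxirane | C[C@@H]1CO1 | starting material
24 | but-3-en-1-ylmagnesium bromide | C=CCC[Mg]Br | starting material
25 | (2R)-hept-6-en-2-ol | C=CCCC[C@@H](C)O | intermediate
26 | 4,4,5,5-tetramethyl-2-vinyl-1,3,2-dioxaborolane | C=CB1OC(C)(C)C(C)(C)O1 | starting material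
27 | (2R,6E)-7-(4,4,5,5-tetramethyl-1,3,2-dioxaborolan-2-yl)hept-6-en-2-ol | C[C@@H](O)CCC/C=C/B1OC(C)(C)C(C)(C)O1 | intermediate
28 | tert-butyl (2E)-4-[(3aS,4S,7aR)-6-[(1E,6R)-6-hydroxyhept-1-en-1-yl]-7-{[(4-methoxybenzyl)oxy]methyl}-2,2-dimethyl-5-oxo-3a,4,5,7a-tetrahydro-1,3-benzodioxol-4-yl]-2-methylbut-2-enoate | C/C(=C\C[C@@H]1C(=O)C(/C=C/CCC[C@@H](C)O)=C(COCc2ccc(OC)cc2)[C@H]2OC(C)(C)O[C@@H]12)C(=O)OC(C)(C)C | intermediate
29 | Pestallic acid O, (2E)-4-[(1S,5R,6S)-5,6-dihydroxy-3-[(1E,6R)-6-hydroxyhept-1-en-1-yl]-4-(hydroxymethyl)-2-oxocyclohex-3-en-1-yl]-2-methylbut-2-enoic acid | C/C(=C\C[C@@H]1C(=O)C(/C=C/CCC[C@@H](C)O)=C(CO)[C@@H](O)[C@H]1O)C(=O)O | target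

**Step count and risks**

Total steps: 17. Longest linear sequence: 14 steps (steps 1, 3 to 13, 16 and 17, from 1 to 29).

The three steps most likely to fail:

Step 9 (pinacol cyclisation). The enal may be over-reduced (conjugate reduction followed by loss of the allylic ether), the γ-silyloxy group may be expelled after a second electron transfer, coupling may turn intermolecular, or the facial control by the allyl-bearing centre may be poor.

Step 7 (formylation to the (Z)-enal). The alkenyllithium may lose the neighbouring alkoxide by β-elimination to an allene, and the α-substituted (Z)-enal may isomerise to the (E)-form on work-up. Fallback: setting out from 11, carbonylative lactonisation of the (Z)-iodo allylic alcohol (Pd(PPh3)4, CO, Et3N, THF, 50 °C) should give the butenolide (5S)-5-[(2S)-1-hydroxypent-4-en-2-yl]-3-{[(4-methoxybenzyl)oxy]methyl}furan-2(5H)-one F1, whose ring fixes the alkene geometry. Reduction with i-Bu2AlH (CH2Cl2, −78 → 0 °C) should give (2S,3S,4E)-5-{[(4-methoxybenzyl)oxy]methyl}-2-(prop-2-en-1-yl)hex-4-ene-1,3,6-triol F2. Silylation (TESCl, imidazole) should give its tris(triethylsilyl) ether F3, and a double Swern oxidation of the two primary TES ethers comes back to the route at 15.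

Step 12 (cross-metathesis). Productive metathesis with the 1,1-disubstituted acrylate may be slow and homodimerisation of 19 may compete. Fallback: setting out from 19, oxidative cleavage of the terminal alkene (OsO4 cat., NaIO4, 2,6-lutidine, dioxane/H2O) should give 2-[(3aS,4S,7aR)-7-{[(4-methoxybenzyl)oxy]methyl}-2,2-dimethyl-5-oxo-3a,4,5,7a-tetrahydro-1,3-benzodioxol-4-yl]acetaldehyde F4. Wittig olefination with tert-butyl 2-(triphenylphosphoranylidene)propanoate (toluene, 60 °C, (E)-selective stabilised ylide) comes back to the route at 21.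

Further compounds
F1 | step 7 | (5S)-5-[(2S)-1-hydroxypent-4-en-2-yl]-3-{[(4-methoxybenzyl)oxy]methyl}furan-2(5H)-one | C=CC[C@@H](CO)[C@H]1OC(=O)C(COCc2ccc(OC)cc2)=C1
F2 | step 7 | (2S,3S,4E)-5-{[(4-methoxybenzyl)oxy]methyl}-2-(prop-2-en-1-yl)hex-4-ene-1,3,6-triol | C=CC[C@@H](CO)[C@@H](O)/C=C(\CO)COCc1ccc(OC)cc1
F3 | step 7 | tris(triethylsilyl) ether of F2 | C=CC[C@@H](CO[Si](CC)(CC)CC)[C@@H](O[Si](CC)(CC)CC)/C=C(\CO[Si](CC)(CC)CC)COCc1ccc(OC)cc1
F4 | step 12 | 2-[(3aS,4S,7aR)-7-{[(4-methoxybenzyl)oxy]methyl}-2,2-dimethyl-5-oxo-3a,4,5,7a-tetrahydro-1,3-benzodioxol-4-yl]acetaldehyde | O=CC[C@@H]1C(=O)C=C(COCc2ccc(OC)cc2)[C@H]2OC(C)(C)O[C@@H]12
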